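**Retrosynthetic overview**
1. Target 12 comes from its 5,4'-diacetate 11 by near-neutral deacetylation, so no base touches the finished flavanone.
2. The C2–aryl bond and the only stereocentre come from a Rh-catalysed asymmetric 1,4-addition of an arylboronic acid to 6-prenylchromone 9.
3. The C6–prenyl bond comes from a Stille coupling on a 6-iodochromone. The iodide is placed ortho to the free 5-OH after O1 is locked in the ring, which settles the 6- versus 8-position question.
4. The chromone comes from a symmetric 2,6-dihydroxyacetophenone plus one carbon from DMF-DMA.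
5. Ring order: ring A is purchased, ring C is closed in step 1 and saturated at C2–C3 in step 5, and ring B is attached intact in step 5.

Assumption: reagents that donate atoms are numbered as compounds, while catalysts, ligands and solvents are not. All numbered reagents and the ligand are taken to be catalogue items.

**Step 1**
Reactants: 1 2',6'-dihydroxy-4'-methoxyacetophenone; 2 N,N-dimethylformamide dimethyl acetal (DMF-DMA)
Product: 3 5-hydroxy-7-methoxy-4H-chromen-4-one
Conditions: 2 (2 equiv), toluene, 90 °C, 3 h; concentrate; conc. HCl, CH2Cl2, 40 °C, 1 h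
Reagents that add atoms: DMF-DMA, COC(OC)N(C)C (supplies the C2 carbon)
Why: This is an enaminone chromone synthesis (condensation at the acetyl CH3, then acid-promoted addition–elimination by an ortho OH), and because the two ortho OH groups of 1 are equivalent only one chromone can form, leaving the other OH as the chelated 5-OH.

**Step 2**
Reactants: 3; 4 N-iodosuccinimide
Product: 5 5-hydroxy-6-iodo-7-methoxy-4H-chromen-4-one
Conditions: NIS (1.02 equiv), DMF, rt, dark, 12 h
Reagents that add atoms: NIS, O=C1CCC(=O)N1I
Why: In this electrophilic aromatic iodination the free 5-OH, hydrogen-bonded to C4=O, makes C5=C6 enol-like and directs neutral I+ to its ortho carbon C6 rather than C8, while the pyranone C3 is much less nucleophilic.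

**Step 3**
Reactants: 5; 6 acetic anhydride
Product: 7 6-iodo-7-methoxy-4-oxo-4H-chromen-5-yl acetate
Conditions: Ac2O (3 equiv), pyridine, DMAP (10 mol %), CH2Cl2, rt
Reagents that add atoms: acetic anhydride, CC(=O)OC(C)=O
Why: DMAP-catalysed O-acetylation masks the peri-hydroxy ketone, which is an acac-type chelator that would tie up Pd and Rh, and it makes the chromone a better Michael acceptor.

**Step 4**
Reactants: 7; 8 tributyl(3-methylbut-2-en-1-yl)stannane
Product: 9 7-methoxy-6-(3-methylbut-2-en-1-yl)-4-oxo-4H-chromen-5-yl acetate
Conditions: 8 (1.3 equiv), Pd(PPh3)4 (5 mol %), DMF, 80–90 °C, Ar; aq KF work-up, chromatography on KF/silica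
Reagents that add atoms: prenyltributylstannane, CCCC[Sn](CCCC)(CCCC)CC=C(C)C
Why: This base-free Stille coupling leaves the acetate and enone intact, and reductive elimination from the aryl–Pd–prenyl species occurs at the unsubstituted allyl terminus to give the linear prenyl group.

**Step 5**
Reactants: 9; 10 4-acetoxyphenylboronic acid
Product: 11 (2S)-2-(4-acetoxyphenyl)-7-methoxy-6-(3-methylbut-2-en-1-yl)-4-oxochroman-5-yl acetate
Conditions: [RhCl(C2H4)2]2 (1.5 mol %), (S)-MeO-F12-BIPHEP [(S)-2,2'-bis(bis(3,4,5-trifluorophenyl)phosphino)-6,6'-dimethoxybiphenyl] (3.3 mol %), aq KOH (5 mol %), 10 (2 equiv), toluene/H2O 10:1, 25 °C; recrystallise to raise ee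
Reagents that add atoms: 4-acetoxyphenylboronic acid, CC(=O)Oc1ccc(B(O)O)cc1 (water supplies only the C3–H)
Why: In this Hayashi–Miyaura asymmetric conjugate addition the (S)-biaryl bisphosphine–Rh–aryl species attacks the C2 Re face (the same sense as (S)-BINAP with cyclohexenone giving the (S)-3-aryl ketone) to set (2S), and the electron-poor ligand allows room-temperature turnover so the Rh enolate is protonated before it can ring-open.

**Step 6**
Reactants: 11
Product: 12 (2S)-5-hydroxy-2-(4-hydroxyphenyl)-7-methoxy-6-(3-methylbut-2-en-1-yl)chroman-4-one
Conditions: NH4OAc (10 equiv), MeOH/H2O 4:1, 25 °C, 8–16 h; work-up at pH 5–6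
Reagents that add atoms: none
Why: Near-neutral solvolysis cleaves both activated aryl acetates without generating the 4'-phenoxide or C3 enolate that cause retro-oxa-Michael racemisation, and without acid that could cyclise the 5-OH onto the prenyl group, so C2 stays (S).

**Compound list**
1 | 2',6'-dihydroxy-4'-methoxyacetophenone | CC(=O)c1c(O)cc(OC)cc1O | starting material
2 | N,N-dimethylformamide dimethyl acetal | COC(OC)N(C)C | starting material (reagent)
3 | 5-hydroxy-7-methoxy-4H-chromen-4-one | COc1cc(O)c2c(c1)OC=CC2=O | intermediate
4 | N-iodosuccinimide | O=C1CCC(=O)N1I | starting material (reagent)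
5 | 5-hydroxy-6-iodo-7-methoxy-4H-chromen-4-one | COc1cc2c(c(O)c1I)C(=O)C=CO2 | intermediate
6 | acetic anhydride | CC(=O)OC(C)=O | starting material (reagent)
7 | 6-iodo-7-methoxy-4-oxo-4H-chromen-5-yl acetate | COc1cc2c(c(OC(C)=O)c1I)C(=O)C=CO2 | intermediate
8 | tributyl(3-methylbut-2-en-1-yl)stannane | CCCC[Sn](CCCC)(CCCC)CC=C(C)C | starting material
9 | 7-methoxy-6-prenyl-4-oxo-4H-chromen-5-yl acetate | COc1cc2c(c(OC(C)=O)c1CC=C(C)C)C(=O)C=CO2 | intermediate
10 | 4-acetoxyphenylboronic acid | CC(=O)Oc1ccc(B(O)O)cc1 | starting material
11 | (2S)-5,4'-di-O-acetyl derivative of the target | COc1cc2c(c(OC(C)=O)c1CC=C(C)C)C(=O)C[C@@H](c1ccc(OC(C)=O)cc1)O2 | intermediate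
12 | (2S)-5-hydroxy-2-(4-hydroxyphenyl)-7-methoxy-6-(3-methylbut-2-en-1-yl)chroman-4-one | COc1cc2c(c(O)c1CC=C(C)C)C(=O)C[C@@H](c1ccc(O)cc1)O2 | target

**Total step count:** 6
**Longest linear sequence:** 6

**Three steps most likely to fail**
1. **Step 5.** The electron-rich 5,6,7-trisubstituted chromone may react slowly, or ee may erode through enolate ring-opening.
   Fallback: prepare racemic 11 by an achiral conjugate addition (Pd(II)/2,2'-bipyridine with 10). Then resolve it by Noyori–Ikariya asymmetric transfer hydrogenation, using the Ru–TsDPEN antipode that reduces the (2R)-ketone to the flavan-4-ol. Unreacted (2S)-11 is recovered, with a maximum yield of 50 %.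
2. **Step 2.** Iodination may give C6/C8 mixtures or 6,8-diiodination.
   Fallback: replace the iodination and Stille steps with a sigmatropic route. Convert the 5-OH of 3 to its 1,1-dimethylpropargyl ether by Cu-catalysed alkylation, semi-hydrogenate with Lindlar catalyst, and run an aromatic Claisen rearrangement. C6 is the only free ortho position, and allyl inversion delivers the linear prenyl group directly.
3. **Step 6.** The hindered 5-OAc may cleave incompletely, or partial racemisation may occur through 4'-phenoxide (quinone-methide) ring-opening.
   Fallback: switch to an acetal protecting-group strategy, using the 5-OMOM chromone and 4-(methoxymethoxy)phenylboronic acid. Both groups are then removed at the end with dilute HCl/MeOH, where flavanone C2 is configurationally stable.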